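**Synthesis proposal for 5,7,8-trimethoxy-2-(2,3,4,5-tetramethoxyphenyl)chromen-4-one**

Retrosynthesis: ring C is opened at the aryl–carbonyl bond C4–C4a (intramolecular Friedel–Crafts acylation), then at O1–C2 (phenoxide addition to an aryl alkynoate), then at C2–C1' (Sonogashira coupling).
Enabling feature: in ring A (C4a, C5, C6, C7, C8, C8a) C4a is the only hydrogen-bearing carbon next to the O1-bearing C8a, since C8 carries OMe; it is ortho to O1 and to the 5-OMe and para to the 7-OMe, so an acyl carbon C4 tethered through O1–C2=C3 can close the pyranone only there.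
Forward: ring A is prepared as 2,3,5-trimethoxyphenol from 2-hydroxy-4,6-dimethoxybenzaldehyde, and ring B as 1-iodo-2,3,4,5-tetramethoxybenzene from 2,3,4-trimethoxybenzaldehyde; ethyl propiolate supplies C2, C3 and C4.
Order of assembly: C2–C1' (Sonogashira), then O1–C2 (oxa-Michael), then ester cleavage, and ring C is formed last at C4–C4a.
Stereochemistry: the target has no stereocentre; the only stereo element on the way is the Z enol ether geometry from anti addition to the alkyne, and it disappears in the aromatic pyranone.

Key step: step 11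

Assumption: the oxa-Michael adduct is drawn as the Z isomer expected from anti addition; an E/Z mixture would be carried forward, since both isomers can converge under the acidic ring closure.

**Route**

Step 1
Reactants: 1 2-hydroxy-4,6-dimethoxybenzaldehyde
Product: 2 2-(benzyloxy)-4,6-dimethoxybenzaldehyde
Conditions: BnBr, K2CO3, DMF, 60 °C
Reagents that add atoms: benzyl bromide, BrCc1ccccc1
Why: Williamson etherification (SN2) of the phenoxide in a polar aprotic solvent, which overcomes the hydrogen bond to the ortho aldehyde and masks the oxygen that later becomes O1.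

Step 2
Reactants: 2 2-(benzyloxy)-4,6-dimethoxybenzaldehyde
Product: 4 2-(benzyloxy)-4,6-dimethoxyphenol, via aryl formate 3 (not isolated)
Conditions: mCPBA, CH2Cl2, 0 °C to rt; aq. NaHCO3 wash; then K2CO3 (cat.), MeOH, rt
Reagents that add atoms: meta-chloroperoxybenzoic acid (mCPBA), OOC(=O)c1cccc(Cl)c1
Why: Baeyer–Villiger oxidation in which the electron-rich trialkoxyaryl group migrates in preference to hydrogen, followed by base-catalysed methanolysis of the labile aryl formate.

Step 3
Reactants: 4 2-(benzyloxy)-4,6-dimethoxyphenol
Product: 5 1-(benzyloxy)-2,3,5-trimethoxybenzene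
Conditions: MeI, K2CO3, DMF, rt
Reagents that add atoms: iodomethane, CI
Why: Williamson O-methylation of the new phenol, done promptly because the electron-rich phenol is sensitive to air, fixes the future 8-OMe.

Step 4
Reactants: 5 1-(benzyloxy)-2,3,5-trimethoxybenzene
Product: 6 2,3,5-trimethoxyphenol
Conditions: H2 (1 atm), 10% Pd/C, EtOAc/MeOH, rt
Reagents that add atoms: none
Why: Catalytic hydrogenolysis of the benzyl ether, to which aryl methyl ethers are inert, should release the phenol that supplies O1 and ring A.

Step 5
Reactants: 7 2,3,4-trimethoxybenzaldehyde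
Product: 9 2,3,4-trimethoxyphenol, via aryl formate 8 (not isolated)
Conditions: mCPBA, CH2Cl2, 0 °C to rt; aq. NaHCO3 wash; then K2CO3 (cat.), MeOH, rt
Reagents that add atoms: meta-chloroperoxybenzoic acid (mCPBA), OOC(=O)c1cccc(Cl)c1
Why: Baeyer–Villiger oxidation with migration of the ortho,para-alkoxy-activated aryl group, then methanolysis of the formate, as is standard for alkoxybenzaldehydes.

Step 6
Reactants: 9 2,3,4-trimethoxyphenol
Product: 10 1,2,3,4-tetramethoxybenzene
Conditions: MeI, K2CO3, DMF, rt
Reagents that add atoms: iodomethane, CI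
Why: Williamson O-methylation of the phenoxide completes the four contiguous methoxy groups of ring B.

Step 7
Reactants: 10 1,2,3,4-tetramethoxybenzene
Product: 11 1-iodo-2,3,4,5-tetramethoxybenzene
Conditions: NIS (1.05 equiv), CF3CO2H (cat.), MeCN, rt
Reagents that add atoms: N-iodosuccinimide, O=C1CCC(=O)N1I
Why: Electrophilic aromatic iodination by acid-activated N-iodosuccinimide, where the two free positions are symmetry-equivalent (each ortho to one OMe and para to another), so a single mono-iodide is expected and stoichiometry limits di-iodination.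

Step 8
Reactants: 11 1-iodo-2,3,4,5-tetramethoxybenzene; 12 ethyl propiolate
Product: 13 ethyl 3-(2,3,4,5-tetramethoxyphenyl)prop-2-ynoate
Conditions: PdCl2(PPh3)2 (cat.), CuI (cat.), K2CO3, THF, 65 °C, slow addition of 12
Reagents that add atoms: none
Why: Sonogashira coupling of the aryl iodide with the terminal alkyne, run with an inorganic base instead of an amine and with slow addition so that conjugate addition to the electron-poor propiolate and its oligomerisation are suppressed.

Step 9
Reactants: 6 2,3,5-trimethoxyphenol; 13 ethyl 3-(2,3,4,5-tetramethoxyphenyl)prop-2-ynoate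
Product: 14 ethyl (Z)-3-(2,3,4,5-tetramethoxyphenyl)-3-(2,3,5-trimethoxyphenoxy)acrylate (aryloxy group cis to the ester)
Conditions: Cs2CO3 (0.3 equiv), dry DMF, 90 °C
Reagents that add atoms: none
Why: Base-mediated oxa-Michael addition of the phenoxide to the β-carbon of the aryl alkynoate forms O1–C2, and anti protonation of the allenolate places the aryloxy group cis to the ester, the known entry to β-aryloxycinnamates.

Step 10
Reactants: 14 ethyl (Z)-3-(2,3,4,5-tetramethoxyphenyl)-3-(2,3,5-trimethoxyphenoxy)acrylate
Product: 15 (Z)-3-(2,3,4,5-tetramethoxyphenyl)-3-(2,3,5-trimethoxyphenoxy)acrylic acid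
Conditions: LiOH, THF/MeOH/H2O, rt to 40 °C; then 1 M HCl to pH 3, 0 °C
Reagents that add atoms: lithium hydroxide, [Li+].[OH-]
Why: Saponification of the ethyl ester by acyl substitution should outpace conjugate displacement of the phenoxide at the hindered, doubly donor-substituted β-carbon, and cold, mild acidification spares the enol ether.

Step 11
Reactants: 15 (Z)-3-(2,3,4,5-tetramethoxyphenyl)-3-(2,3,5-trimethoxyphenoxy)acrylic acid
Product: 17 5,7,8-trimethoxy-2-(2,3,4,5-tetramethoxyphenyl)chromen-4-one, via mixed anhydride 16 (not isolated)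
Conditions: (CF3CO)2O (2–3 equiv), CH2Cl2, 0 °C to rt
Reagents that add atoms: none
Why: Trifluoroacetic anhydride converts the acid into the mixed anhydride 16, an acylium equivalent whose acyl carbon (future C4) is attacked by the arene carbon ortho to the ether oxygen (future C4a), and loss of a proton from the arenium ion together with trifluoroacetate gives the aryl ketone, an intramolecular Friedel–Crafts acylation. The closest known reaction type is the acid-mediated ring closure of β-aryloxycinnamic acids to flavones and of aryloxyfumaric acids to chromone-2-carboxylates. The only ring formed is the 4-pyranone ring C, closed in a six-membered mode at C4–C4a (6-exo-trig at the acyl carbon of 16), and the product is aromatic at once because the acrylic acid already has the oxidation level of the flavone. No stereocentre is created and the Z geometry of the enol ether is consumed. The step needs attack by ring A rather than by C6' of ring B (which would give a five-membered indenone); this is secured by the Z geometry that holds the carboxyl beside the aryloxy group, by the six- over five-membered preference and by the phloroglucinol-type activation of C4a, while the OMe on C8 leaves no second site on ring A. The mild activation, free of Lewis acids, should leave the seven methyl ethers untouched.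

**Compound list**

1 | 2-hydroxy-4,6-dimethoxybenzaldehyde | COc1cc(O)c(C=O)c(OC)c1 | starting material
2 | 2-(benzyloxy)-4,6-dimethoxybenzaldehyde | COc1cc(OCc2ccccc2)c(C=O)c(OC)c1 | intermediate
3 | 2-(benzyloxy)-4,6-dimethoxyphenyl formate | COc1cc(OCc2ccccc2)c(OC=O)c(OC)c1 | intermediate
4 | 2-(benzyloxy)-4,6-dimethoxyphenol | COc1cc(OCc2ccccc2)c(O)c(OC)c1 | intermediate
5 | 1-(benzyloxy)-2,3,5-trimethoxybenzene | COc1cc(OC)c(OC)c(OCc2ccccc2)c1 | intermediate
6 | 2,3,5-trimethoxyphenol | COc1cc(O)c(OC)c(OC)c1 | intermediate
7 | 2,3,4-trimethoxybenzaldehyde | COc1ccc(C=O)c(OC)c1OC | starting material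
8 | 2,3,4-trimethoxyphenyl formate | COc1ccc(OC=O)c(OC)c1OC | intermediate
9 | 2,3,4-trimethoxyphenol | COc1ccc(O)c(OC)c1OC | intermediate
10 | 1,2,3,4-tetramethoxybenzene | COc1ccc(OC)c(OC)c1OC | intermediate
11 | 1-iodo-2,3,4,5-tetramethoxybenzene | COc1cc(I)c(OC)c(OC)c1OC | intermediate
12 | ethyl propiolate | C#CC(=O)OCC | starting material
13 | ethyl 3-(2,3,4,5-tetramethoxyphenyl)prop-2-ynoate | CCOC(=O)C#Cc1cc(OC)c(OC)c(OC)c1OC | intermediate
14 | ethyl (Z)-3-(2,3,4,5-tetramethoxyphenyl)-3-(2,3,5-trimethoxyphenoxy)acrylate | CCOC(=O)/C=C(\Oc1cc(OC)cc(OC)c1OC)c1cc(OC)c(OC)c(OC)c1OC | intermediate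
15 | (Z)-3-(2,3,4,5-tetramethoxyphenyl)-3-(2,3,5-trimethoxyphenoxy)acrylic acid | OC(=O)/C=C(\Oc1cc(OC)cc(OC)c1OC)c1cc(OC)c(OC)c(OC)c1OC | intermediate
16 | (Z)-3-(2,3,4,5-tetramethoxyphenyl)-3-(2,3,5-trimethoxyphenoxy)acrylic trifluoroacetic anhydride | O=C(/C=C(\Oc1cc(OC)cc(OC)c1OC)c1cc(OC)c(OC)c(OC)c1OC)OC(=O)C(F)(F)F | intermediate
17 | 5,7,8-trimethoxy-2-(2,3,4,5-tetramethoxyphenyl)chromen-4-one | COc1cc(-c2cc(=O)c3c(OC)cc(OC)c(OC)c3o2)c(OC)c(OC)c1OC | target

**Step count**

Total: 11 steps. Longest linear sequence: 7 steps (steps 1, 2, 3, 4, 9, 10, 11; the branch through steps 5, 6, 7, 8 is equally long).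

**Steps most likely to fail**

Step 9. Conjugate addition to an alkynoate whose β-carbon is deactivated by an ortho- and para-methoxylated aryl group may be slow, and at the temperature then needed the phenoxide may attack the ester instead. The fallback sets out from 13 and forms O1–C2 by substitution at an sp2 carbon rather than by addition to the alkyne. Hydroiodination of 13 (NaI, AcOH, 80 °C) should give ethyl (Z)-3-iodo-3-(2,3,4,5-tetramethoxyphenyl)acrylate F1. An Ullmann-type vinylation of phenol 6 with this iodide (CuI, N,N-dimethylglycine, Cs2CO3, dioxane, 90 °C) should then give the aryl vinyl ether with retention of geometry, and the route is rejoined at 14.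

Step 11. The aryl enol ether may be cleaved by acid (protonation at C3 and loss of the phenol) before acylation, the very electron-rich ring A may be trifluoroacetylated intermolecularly, or any E isomer may close onto ring B. The fallback closes ring C at O1–C2 instead and sets out from 6 and 10. Ortho-acetylation of 6 (AcOH, BF3·OEt2, 90 °C, Fries type) should give 1-(2-hydroxy-3,4,6-trimethoxyphenyl)ethan-1-one F2. Rieche formylation of 10 (Cl2CHOMe, TiCl4, CH2Cl2, 0 °C) should give 2,3,4,5-tetramethoxybenzaldehyde F3. Claisen–Schmidt condensation of the two (KOH, EtOH, rt) should give (E)-1-(2-hydroxy-3,4,6-trimethoxyphenyl)-3-(2,3,4,5-tetramethoxyphenyl)prop-2-en-1-one F4. Oxidative cyclisation of this chalcone (I2 cat., DMSO, 130 °C) should deliver the flavone, and the route is rejoined at 17.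

Step 8. Base-induced oligomerisation and alkyne homocoupling of the propiolate may outrun the slow oxidative addition of the electron-rich, ortho-substituted iodide to palladium. The fallback sets out from 11 and installs the ester after the coupling. Sonogashira coupling with trimethylsilylacetylene (PdCl2(PPh3)2, CuI, Et3N, THF, 50 °C) should give trimethyl[(2,3,4,5-tetramethoxyphenyl)ethynyl]silane F5. Desilylation (K2CO3, MeOH, rt) should give 1-ethynyl-2,3,4,5-tetramethoxybenzene F6. Deprotonation with n-BuLi (THF, −78 °C) and trapping of the lithium acetylide with ethyl chloroformate should give the alkynoate, and the route is rejoined at 13.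

**Further compounds**

F1 | step 9 | ethyl (Z)-3-iodo-3-(2,3,4,5-tetramethoxyphenyl)acrylate | CCOC(=O)/C=C(\I)c1cc(OC)c(OC)c(OC)c1OC
F2 | step 11 | 1-(2-hydroxy-3,4,6-trimethoxyphenyl)ethan-1-one | COc1cc(OC)c(C(C)=O)c(O)c1OC
F3 | step 11 | 2,3,4,5-tetramethoxybenzaldehyde | COc1cc(C=O)c(OC)c(OC)c1OC
F4 | step 11 | (E)-1-(2-hydroxy-3,4,6-trimethoxyphenyl)-3-(2,3,4,5-tetramethoxyphenyl)prop-2-en-1-one | COc1cc(OC)c(C(=O)/C=C/c2cc(OC)c(OC)c(OC)c2OC)c(O)c1OC
F5 | step 8 | trimethyl[(2,3,4,5-tetramethoxyphenyl)ethynyl]silane | COc1cc(C#C[Si](C)(C)C)c(OC)c(OC)c1OC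
F6 | step 8 | 1-ethynyl-2,3,4,5-tetramethoxybenzene | COc1cc(C#C)c(OC)c(OC)c1OC
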